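**Retrosynthetic overview**
- Target ⇒ Δ7 enal: the C6 hydroxyl comes last, by vinylogous Rubottom oxidation of the 17-silyloxy-6,8(17)-diene, with oxygen delivered to the face opposite the C10 methyl.
- Δ7 enal ⇒ methyl 16-formyloxy-ent-labda-7,13-dien-15-oate: allylic oxidation of the C17 methyl.
- Bicycle ⇒ acyclic (2E,6E,10E)-tetraene ester: one proton-initiated cation–olefin cascade as in copalyl-type biosynthesis, ring A first (C4–C5) and then ring B (C9–C10); C5, C9 and C10 are set together by a chiral Brønsted acid while the complete oxidised side chain rides through.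
- Tetraene ester ⇒ (E,E)-farnesylacetone: C13=C14 by Wittig olefination of an α-formyloxy ketone, C16–O by kinetic bromination at the methyl group and formate displacement.

Assumption: geometrically pure (5E,9E)-farnesylacetone is purchasable; ring positions use labdane numbering (C15 ester carbon, C16 the CH2O carbon, C17 the formyl carbon, C20 the C10 methyl).

**Route**

Step 1
Reactants: 1 (5E,9E)-6,10,14-trimethylpentadeca-5,9,13-trien-2-one
Product: 4 (5E,9E)-1-bromo-6,10,14-trimethylpentadeca-5,9,13-trien-2-one, via lithium enolate 2 (not isolated), via trimethylsilyl enol ether 3 (not isolated)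
Conditions: LiN(SiMe3)2, THF, −78 °C; Me3SiCl; then NBS, −78 → 0 °C
Reagents that add atoms: N-bromosuccinimide, O=C1CCC(=O)N1Br
Why: Kinetic deprotonation by the hindered amide takes the methyl proton, and the derived terminal silyl enol ether is brominated by NBS much faster than the three trisubstituted alkenes (regioselective α-halogenation via a silyl enol ether); no stereocentre is formed.

Step 2
Reactants: 4 (5E,9E)-1-bromo-6,10,14-trimethylpentadeca-5,9,13-trien-2-one; 5 sodium formate
Product: 6 (5E,9E)-6,10,14-trimethyl-2-oxopentadeca-5,9,13-trien-1-yl formate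
Conditions: HCO2Na (3 equiv), dry DMF, 23 °C
Reagents that add atoms: sodium formate, [Na+].[O-]C=O
Why: SN2 displacement of the activated α-keto bromide by formate (carboxylate alkylation) installs the C16 formate directly; no stereocentre is formed.

Step 3
Reactants: 6 (5E,9E)-6,10,14-trimethyl-2-oxopentadeca-5,9,13-trien-1-yl formate; 7 methyl (triphenyl-λ5-phosphanylidene)acetate
Product: 8 methyl (2E,6E,10E)-3-[(formyloxy)methyl]-7,11,15-trimethylhexadeca-2,6,10,14-tetraenoate
Conditions: Ph3P=CHCO2Me (1.5 equiv), toluene, 80 °C; chromatography to remove the minor (2Z) isomer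
Reagents that add atoms: methyl (triphenyl-λ5-phosphanylidene)acetate, COC(=O)C=P(c1ccccc1)(c1ccccc1)c1ccccc1
Why: Wittig olefination with a stabilised ylide under neutral, salt-free conditions spares the formate, and α-oxygenated ketones place the ester trans to the CH2O group, which gives the required (2E) alkene with the ester cis to the chain.

Step 4
Reactants: 8 methyl (2E,6E,10E)-3-[(formyloxy)methyl]-7,11,15-trimethylhexadeca-2,6,10,14-tetraenoate
Product: 9 methyl (5R,9R,10R,13E)-16-formyloxylabda-7,13-dien-15-oate (ent-labdane series)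
Conditions: (S)-2'-(2-fluorobenzyloxy)-1,1'-binaphthalen-2-ol (2.2 equiv), SnCl4 (2.0 equiv), toluene, −78 °C, 48 h; aq NaHCO3
Reagents that add atoms: none
Why: Proposed new method: the SnCl4-activated phenolic proton of the (S)-binaphthol ether is delivered to one enantioface of the terminal, most basic C3=C4 alkene, the C4 cation is trapped by the (E)-C5=C10 alkene and the C10 cation by the (E)-C8=C9 alkene through a chair–chair array (anti additions put 5-H trans and C11 cis to the C10 methyl, so C5, C9 and C10 are set at once, in the ent sense because the (R)-acid gives the normal ambrox series), and the enoate alkene is too electron-poor to add, so the C8 cation ends by loss of H7 to the C7=C8 alkene; the closest known reaction type is the Yamamoto–Ishihara Lewis acid-assisted chiral Brønsted acid cyclisation of homofarnesol derivatives and homo(polyprenyl)arenes, together with the superacid cyclisation of farnesyl acetate to drimenyl acetate, here stretched to a substrate without an internal nucleophile.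

Step 5
Reactants: 9 methyl (5R,9R,10R,13E)-16-formyloxylabda-7,13-dien-15-oate
Product: 11 methyl (5R,9S,10R,13E)-16-formyloxy-17-oxolabda-7,13-dien-15-oate, via 17-hydroxy allylic alcohol 10 (not isolated)
Conditions: SeO2 (1.5 equiv), 1,4-dioxane, 4 Å MS, 80 °C
Reagents that add atoms: selenium dioxide, O=[Se]=O
Why: SeO2 allylic oxidation (ene reaction at C7, then [2,3]-sigmatropic shift) takes the methyl group on the more substituted alkene carbon in preference to the C9 methine and carries the primary allylic alcohol on to the enal, while the electron-poor side-chain enoate is inert; no stereocentre is touched.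

Step 6
Reactants: 11 methyl (5R,9S,10R,13E)-16-formyloxy-17-oxolabda-7,13-dien-15-oate
Product: 12 methyl (5R,9S,10S,8(17)Z,13E)-16-formyloxy-17-(triethylsilyloxy)labda-6,8(17),13-trien-15-oate
Conditions: Et3SiOTf (1.3 equiv), Et3N (2.5 equiv), CH2Cl2, −78 → 0 °C; filtration through Et3N-deactivated silica
Reagents that add atoms: triethylsilyl trifluoromethanesulfonate, CC[Si](CC)(CC)OS(=O)(=O)C(F)(F)F
Why: Soft enolisation (O-silylation of the aldehyde, then removal of the only vinylogously acidic proton, at C6) gives the 1-silyloxy-1,3-diene; the enol ether geometry is of no consequence and C5, C9 and C10 are untouched.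

Step 7
Reactants: 12 methyl (5R,9S,10S,8(17)Z,13E)-16-formyloxy-17-(triethylsilyloxy)labda-6,8(17),13-trien-15-oate
Product: 14 methyl (5R,6R,9S,10S,13E)-16-formyloxy-6-hydroxy-17-oxolabda-7,13-dien-15-oate, via 6,7-epoxy silyl enol ether 13 (not isolated)
Conditions: DMDO (1.05 equiv, acetone), CH2Cl2, −78 °C; then AcOH–THF–H2O, 0 °C
Reagents that add atoms: dimethyldioxirane, CC1(C)OO1
Why: Vinylogous Rubottom oxidation, the same reaction type as the peracid conversion of steroid 3,5-dienol ethers to 6-hydroxy-4-en-3-ones: DMDO epoxidises the remote C6=C7 bond from the face opposite the axial C10 and C4 methyl groups, the enol ether opens the vinyl epoxide and hydrolysis releases the γ-hydroxy enal, which sets C6 as R with the hydroxyl equatorial and trans to the C10 methyl.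

**Compound list**
1 | (5E,9E)-6,10,14-trimethylpentadeca-5,9,13-trien-2-one [(E,E)-farnesylacetone] | CC(=O)CC/C=C(\C)CC/C=C(\C)CCC=C(C)C | starting material
2 | lithium (5E,9E)-6,10,14-trimethylpentadeca-1,5,9,13-tetraen-2-olate | [Li]OC(=C)CC/C=C(\C)CC/C=C(\C)CCC=C(C)C | intermediate (not isolated)
3 | trimethyl{[(5E,9E)-6,10,14-trimethylpentadeca-1,5,9,13-tetraen-2-yl]oxy}silane | C[Si](C)(C)OC(=C)CC/C=C(\C)CC/C=C(\C)CCC=C(C)C | intermediate (not isolated)
4 | (5E,9E)-1-bromo-6,10,14-trimethylpentadeca-5,9,13-trien-2-one | BrCC(=O)CC/C=C(\C)CC/C=C(\C)CCC=C(C)C | intermediate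
5 | sodium formate | [Na+].[O-]C=O | starting material
6 | (5E,9E)-6,10,14-trimethyl-2-oxopentadeca-5,9,13-trien-1-yl formate | O=COCC(=O)CC/C=C(\C)CC/C=C(\C)CCC=C(C)C | intermediate
7 | methyl (triphenyl-λ5-phosphanylidene)acetate | COC(=O)C=P(c1ccccc1)(c1ccccc1)c1ccccc1 | starting material
8 | methyl (2E,6E,10E)-3-[(formyloxy)methyl]-7,11,15-trimethylhexadeca-2,6,10,14-tetraenoate | COC(=O)/C=C(\CC/C=C(\C)CC/C=C(\C)CCC=C(C)C)COC=O | intermediate
9 | methyl (5R,9R,10R,13E)-16-formyloxylabda-7,13-dien-15-oate (ent-labdane; trans-decalin, C11 cis to the C10 methyl) | COC(=O)/C=C(\CC[C@@H]1C(C)=CC[C@@H]2C(C)(C)CCC[C@@]12C)COC=O | intermediate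
10 | methyl (5R,9S,10R,13E)-16-formyloxy-17-hydroxylabda-7,13-dien-15-oate | COC(=O)/C=C(\CC[C@@H]1C(CO)=CC[C@@H]2C(C)(C)CCC[C@@]12C)COC=O | intermediate (not isolated)
11 | methyl (5R,9S,10R,13E)-16-formyloxy-17-oxolabda-7,13-dien-15-oate | COC(=O)/C=C(\CC[C@@H]1C(C=O)=CC[C@@H]2C(C)(C)CCC[C@@]12C)COC=O | intermediate
12 | methyl (5R,9S,10S,8(17)Z,13E)-16-formyloxy-17-(triethylsilyloxy)labda-6,8(17),13-trien-15-oate (silyloxy cis to C9) | COC(=O)/C=C(\CC[C@@H]1/C(=C\O[Si](CC)(CC)CC)C=C[C@@H]2C(C)(C)CCC[C@@]12C)COC=O | intermediate
13 | methyl (5R,6S,7R,9S,10S,8(17)E,13E)-6,7-epoxy-16-formyloxy-17-(triethylsilyloxy)labda-8(17),13-dien-15-oate (epoxide oxygen on the face opposite the C10 methyl) | COC(=O)/C=C(\CC[C@@H]1/C(=C\O[Si](CC)(CC)CC)[C@H]3O[C@H]3[C@@H]2C(C)(C)CCC[C@@]12C)COC=O | intermediate (not isolated)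
14 | methyl (2E)-5-[(1S,4R,4aR,8aS)-2-formyl-4-hydroxy-5,5,8a-trimethyl-1,4,4a,5,6,7,8,8a-octahydronaphthalen-1-yl]-3-[(formyloxy)methyl]pent-2-enoate (labdane numbering 5R,6R,9S,10S,13E) | COC(=O)/C=C(\CC[C@@H]1C(C=O)=C[C@@H](O)[C@@H]2C(C)(C)CCC[C@@]12C)COC=O | target

**Totals**
Total step count: 7. Longest linear sequence: 7.

**Steps most likely to fail**

Step 4 (bicyclisation). The risks are: moderate enantiomeric excess without an aryl or heteroatom terminator; SnCl4 tied up by the two ester groups; proton loss to the 8(17) or 8(9) alkene; a stop after ring A; or a third ring closure onto the enoate. The fallback sets out from 8 and comes back to the route at 9. Compound 8 is cyclised by iodonium initiation instead of protonation, with N-iodosuccinimide and a stoichiometric binaphthol-derived chiral phosphoramidite promoter (enantiomer chosen for the ent series) in toluene at −40 °C. This gives methyl (13E)-16-formyloxy-3-iodolabda-7,13-dien-15-oate of the ent series (3R, iodine equatorial and cis to the C10 methyl) F1. Radical deiodination of F1 with Bu3SnH and AIBN in toluene at 80 °C then gives 9.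

Step 5 (SeO2 oxidation). The risks are attack at the C9 methine, a stop at the alcohol and loss of the formate. The fallback sets out from 9 and comes back to the route at 11. Schenck ene photo-oxygenation of 9 (O2, tetraphenylporphyrin, visible light, CH2Cl2, 0 °C) from the face opposite the C10 methyl gives the 7-hydroperoxy-8(17)-ene F2. PPh3 in the same flask reduces it to the 7-hydroxy-8(17)-ene F3. Catalytic Ph3SiOReO3 transposes this allylic alcohol to the primary 17-alcohol 10, which is isolated here, and MnO2 in CH2Cl2 oxidises 10 to 11.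

Step 7 (γ-hydroxylation). The risks are attack at C8 instead of C6, the wrong face and over-oxidation. The fallback sets out from 11 and comes back to the route at 14. Compound 11 is deconjugated by KN(SiMe3)2 in THF at −78 °C followed by a kinetic AcOH quench, which gives the β,γ-unsaturated aldehyde methyl (13E)-16-formyloxy-17-oxolabda-6,13-dien-15-oate F4 (8-H on the face opposite the C10 methyl; this centre is lost again later). DMDO epoxidises its only electron-rich alkene from the face opposite the C10 methyl to give the 6,7-epoxy aldehyde F5. Et3N in CH2Cl2 opens the epoxide by β-elimination (E1cB) to give 14 with the same C6 configuration.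

**Further compounds**
F1 | step 4 | methyl (13E)-16-formyloxy-3-iodolabda-7,13-dien-15-oate, ent series, 3R (iodine equatorial, cis to the C10 methyl) | COC(=O)/C=C(\CC[C@@H]1C(C)=CC[C@@H]2C(C)(C)[C@H](I)CC[C@@]12C)COC=O
F2 | step 5 | methyl (13E)-16-formyloxy-7-hydroperoxylabda-8(17),13-dien-15-oate, ent series (OOH axial, trans to the C10 methyl) | COC(=O)/C=C(\CC[C@@H]1C(=C)[C@@H](OO)C[C@@H]2C(C)(C)CCC[C@@]12C)COC=O
F3 | step 5 | methyl (13E)-16-formyloxy-7-hydroxylabda-8(17),13-dien-15-oate, ent series (OH axial, trans to the C10 methyl) | COC(=O)/C=C(\CC[C@@H]1C(=C)[C@@H](O)C[C@@H]2C(C)(C)CCC[C@@]12C)COC=O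
F4 | step 7 | methyl (13E)-16-formyloxy-17-oxolabda-6,13-dien-15-oate, ent series (8-H on the face opposite the C10 methyl) | COC(=O)/C=C(\CC[C@@H]1[C@H](C=O)C=C[C@@H]2C(C)(C)CCC[C@@]12C)COC=O
F5 | step 7 | methyl (13E)-6,7-epoxy-16-formyloxy-17-oxolabd-13-en-15-oate, ent series (epoxide oxygen on the face opposite the C10 methyl) | COC(=O)/C=C(\CC[C@@H]1[C@H](C=O)[C@H]3O[C@H]3[C@@H]2C(C)(C)CCC[C@@]12C)COC=O
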